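Start at early times: this flask, followed so far as the blue run, begins with none of the solid reagent in solution, and at 10.0 s the single product reads 0.6%.

- blue: substrate 0.20 M; solid reagent 0.20 M; the very flask that is asked about, followed so far
- flask: substrate 0.20 M; solid reagent 0.200 M; time 3.0 min
- blue (time / s: single product / %): 10.0: 0.6; 20.0: 4.1; 30.0: 7.3; 50.0: 15.1; 80.0: 28.8

(readings scatter by 1 percentage point)
- solid, in amounts per volume of the solution: solid reagent
- the numbers in the tables scatter by 1 percentage point (one standard deviation)
- at the start none of the solid reagent is in solution
- the reaction counts as stopped when no species that holds the substrate changes by six tenths of a point or more over the second half of the time
* the state of affairs at 3.0 min: stopped, and by what, or still going (for what has run out or reacted, a solid counts together with what of it has only dissolved) (all of the substrate has reacted / the partner has run out first / it is still moving / forward and back rates have come level)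
* how much single product there is at 3.0 min, in percent of the substrate charged
* amount of single product if the flask were left three thousand times as long, in percent of the substrate charged

Take the partner in solution as the concentration that sets the order of the rate. While it stands steady, the substrate falls pseudo-first-order. So divide the product gained per time by the fraction of substrate still there, and take the ladder rung by rung.

The first rung is the climb of the partner: this rate reads 0.204 min⁻¹ between the second and third readings. Between the last two it reads more, and call that value the standing rate: 0.351 min⁻¹. Both are readings and carry the scatter.

The next rung is the substrate: the standing rate gives it a half-life of 1.97 min, shorter than the 3.0 min asked about. Hold the standing rate from the middle of those two readings up to that time, and my own reckoning gives 60.2% single product, still moving.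

The forecast says it is still moving, with 74% at that time and 100% in the long run, and its ground is “the active partner is still building up”. Its 74% stands above my figure; it is what a straight line through the last two readings gives.

The flask gives: it is still moving, with 61.6% at the asked time and 90.5% on the long stay asked about.

    substrate + partner → single product (k = 0.300 M⁻¹ s⁻¹)
    partner + single product → bis adduct (k = 0.00700 M⁻¹ s⁻¹)
    solid reagent ⇌ partner, rate k3*(cs3 - [partner]) while solid is left; crystals form when [partner] > cs3 (solubility = 0.150 M, k = 0.00650 s⁻¹)

Against the 60.2% reckoned from the half-life of 1.97 min, the flask stands at 61.6%; at that time single product is made 26.2 times faster than it is used up, each step taken net, and its half-life by the step to bis adduct, 91 min at 1.45 min, is longer than the 3.0 min. Charge the same flask with 0.080 M of solid reagent, 0.400 equiv, and at 3.00 min the solid reagent stands at 0%, the substrate at 60.5% and the single product at 39.2%, while the partner remaining puts the substrate's half-life at 64.2 min.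

The data stem from a simulated flask from invented constants; noise was put on by code.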